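**Retrosynthesis**
1. The target comes from Pd/C hydrogenolysis of the two aryl benzyl ethers. Before that, 9-BBN hydroboration–oxidation of a (Z)-2-benzylidene-3-aryl-tetrahydrofuran-4-ol sets C1 and C2.
2. The benzylidene THF comes from Pd(II) 5-exo-dig cycloisomerisation of an alkyne diol, so the ring is formed after the coupling.
3. The late coupling joins the C2–C3 bond. An Et2Al-alkynyl (C16 aryl alkyne) opens a cis-3-aryl-2,3-epoxy alcohol (C17) at the benzylic carbon with inversion. This sets C3 and C4.
4. The epoxy alcohol comes from Sharpless AE of the Z-cinnamyl alcohol, built from 4-bromoguaiacol ether by Sonogashira then Lindlar. The alkyne comes from benzyl vanillin by Corey–Fuchs. Both aryl pieces come from guaiacol, which comes from catechol.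

Assumptions: all phenols are carried as benzyl ethers to the last step. The benzylic alcohol tolerates brief Pd/C hydrogenolysis, as in related 7-hydroxylignans.

**Route**

**Step 1**
Reactants: 1 catechol
Product: 2 guaiacol (2-methoxyphenol)
Conditions: (MeO)2CO, cat. K2CO3, 160 °C, sealed tube
Reagents that add atoms: dimethyl carbonate, COC(=O)OC
Why: Base-catalysed O-methylation with dimethyl carbonate stops largely at the mono-ether because the guaiacol phenoxide is less reactive; no stereocentre is involved.

**Step 2**
Reactants: 2 guaiacol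
Product: 3 4-bromo-2-methoxyphenol
Conditions: NBS, cat. i-Pr2NH, CH2Cl2, −78 °C → rt
Reagents that add atoms: N-bromosuccinimide, O=C1CCC(=O)N1Br
Why: Electrophilic aromatic bromination occurs para to the strongly activating OH.

**Step 3**
Reactants: 3 4-bromo-2-methoxyphenol
Product: 4 1-(benzyloxy)-4-bromo-2-methoxybenzene
Conditions: BnBr, K2CO3, DMF, 60 °C
Reagents that add atoms: benzyl bromide, BrCc1ccccc1
Why: Williamson etherification protects the phenol as a benzyl ether that survives the Pd, Al and borane steps.

**Step 4**
Reactants: 4 aryl bromide; 5 propargyl alcohol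
Product: 6 3-[4-(benzyloxy)-3-methoxyphenyl]prop-2-yn-1-ol
Conditions: Pd(PPh3)2Cl2 (3 mol%), CuI (5 mol%), Et3N, 70 °C
Reagents that add atoms: none
Why: Sonogashira coupling joins the aryl and the C3 unit; there is no stereocentre.

**Step 5**
Reactants: 6
Product: 7 (Z)-3-[4-(benzyloxy)-3-methoxyphenyl]prop-2-en-1-ol
Conditions: H2 (1 atm), Lindlar catalyst, quinoline, EtOAc, rt
Reagents that add atoms: none
Why: Syn hydrogenation on the poisoned catalyst stops at the cis-alkene, fixing the Z geometry needed for a cis-epoxide.

**Step 6**
Reactants: 7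
Product: 8 [(2R,3S)-3-(4-benzyloxy-3-methoxyphenyl)oxiran-2-yl]methanol (cis-epoxy alcohol)
Conditions: Ti(OiPr)4 (10 mol%), D-(−)-DET (12 mol%), TBHP, 4 Å MS, CH2Cl2, −20 °C
Reagents that add atoms: tert-butyl hydroperoxide, CC(C)(C)OO
Why: Sharpless asymmetric epoxidation delivers oxygen to one face of the allylic alcohol. D-(−)-DET gives the 2R configuration at the carbon that becomes C4, and syn delivery to the Z-alkene makes the epoxide cis, which becomes the cis-aryl/OH relationship.

**Step 7**
Reactants: 2 guaiacol; 9 glyoxylic acid
Product: 10 4-hydroxy-3-methoxymandelic acid (racemic)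
Conditions: aq. NaOH (2.2 equiv), 0 → 25 °C; then H3O+
Reagents that add atoms: none
Why: Hydroxyalkylation of the guaiacolate at the para position (Friedel–Crafts type) gives the mandelic acid. Its racemic carbinol centre is destroyed in the next step.

**Step 8**
Reactants: 10
Product: 11 vanillin
Conditions: O2 (air), cat. Cu(OH)2, aq. NaOH, 80 °C; then H3O+
Reagents that add atoms: none
Why: Copper-catalysed oxidative decarboxylation of the mandelate gives the aldehyde.

**Step 9**
Reactants: 11 vanillin
Product: 12 4-(benzyloxy)-3-methoxybenzaldehyde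
Conditions: BnBr, K2CO3, DMF, 60 °C
Reagents that add atoms: benzyl bromide, BrCc1ccccc1
Why: Williamson etherification protects the phenol.

**Step 10**
Reactants: 12
Product: 13 4-(benzyloxy)-1-(2,2-dibromovinyl)-2-methoxybenzene
Conditions: CBr4, PPh3, CH2Cl2, 0 °C → rt
Reagents that add atoms: carbon tetrabromide, BrC(Br)(Br)Br
Why: Corey–Fuchs (Ramirez) dibromo-olefination converts the aldehyde to the gem-dibromoalkene.

**Step 11**
Reactants: 13
Product: 14 4-(benzyloxy)-1-ethynyl-2-methoxybenzene
Conditions: n-BuLi (2.2 equiv), THF, −78 °C → rt; then H2O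
Reagents that add atoms: none
Why: Lithium–halogen exchange and elimination (Fritsch–Buttenberg–Wiechell) give the lithium acetylide, which is protonated on workup.

**Step 12 (late coupling of the two fragments)**
Reactants: 14 aryl alkyne; 8 cis-epoxy alcohol
Product: 15 (2S,3S)-3-(4-benzyloxy-3-methoxyphenyl)-3-[(4-benzyloxy-3-methoxyphenyl)ethynyl]propane-1,2-diol. This is the alkyne diol with C3 and C4 set, with C3 carrying the aryl and the alkyne; it is drawn by the SMILES in the list.
Conditions: 14, n-BuLi, THF/hexane, −78 °C; Et2AlCl, toluene, −78 → 0 °C; then 8, 0 °C → rt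
Reagents that add atoms: none
Why: The alkynylalane opens the 2,3-epoxy alcohol regioselectively at the benzylic C3 with inversion, the free OH directing the aluminium. The cis-epoxide therefore gives the C3/C4 relationship that becomes the cis-3-aryl-4-hydroxy THF.

**Step 13**
Reactants: 15
Product: 16 (Z)-2-(arylmethylene)-3-aryl-tetrahydrofuran-4-ol, the exocyclic enol ether with Ar′ cis to the ring O
Conditions: PdCl2(MeCN)2 (5 mol%), solid NaHCO3, THF, 23 °C; crude used directly
Reagents that add atoms: none
Why: Pd(II) 5-exo-dig hydroalkoxylation by the primary OH proceeds by anti-oxypalladation and protodepalladation, forming the THF ring and the Z enol ether. C3 and C4 are untouched.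

**Step 14**
Reactants: 16
Product: 17 bis-O-benzyl derivative of the target
Conditions: 9-BBN (3 equiv), THF, 0 °C → rt; then 30% H2O2, 3 M NaOH, 0 °C
Reagents that add atoms: hydrogen peroxide, OO
Why: Hydroboration of an enol ether places boron on the benzylic carbon C1 and hydrogen on C2. Syn addition from the face opposite the cis C3-aryl and C4-OH puts H on C2 trans to the aryl, which makes C1 cis. The Z geometry fixes C1 as R, and oxidation proceeds with retention.

**Step 15**
Reactants: 17
Product: 18 target
Conditions: H2 (1 atm), 10% Pd/C, EtOAc/EtOH, rt, 1–2 h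
Reagents that add atoms: none
Why: Hydrogenolysis removes both phenolic benzyl ethers, and no stereocentre is touched.

**Compound list**

1 | catechol | Oc1ccccc1O | starting material
2 | guaiacol | COc1ccccc1O | intermediate
3 | 4-bromo-2-methoxyphenol | COc1cc(Br)ccc1O | intermediate
4 | 1-(benzyloxy)-4-bromo-2-methoxybenzene | COc1cc(Br)ccc1OCc1ccccc1 | intermediate
5 | propargyl alcohol | C#CCO | starting material
6 | 3-[4-(benzyloxy)-3-methoxyphenyl]prop-2-yn-1-ol | COc1cc(C#CCO)ccc1OCc1ccccc1 | intermediate
7 | (Z)-3-[4-(benzyloxy)-3-methoxyphenyl]prop-2-en-1-ol | COc1cc(/C=C\CO)ccc1OCc1ccccc1 | intermediate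
8 | [(2R,3S)-3-(4-benzyloxy-3-methoxyphenyl)oxiran-2-yl]methanol | COc1cc([C@@H]2O[C@@H]2CO)ccc1OCc1ccccc1 | intermediate
9 | glyoxylic acid | O=CC(=O)O | starting material
10 | 4-hydroxy-3-methoxymandelic acid (racemic) | COc1cc(C(O)C(=O)O)ccc1O | intermediate
11 | vanillin | COc1cc(C=O)ccc1O | intermediate
12 | 4-(benzyloxy)-3-methoxybenzaldehyde | COc1cc(C=O)ccc1OCc1ccccc1 | intermediate
13 | 4-(benzyloxy)-1-(2,2-dibromovinyl)-2-methoxybenzene | COc1cc(C=C(Br)Br)ccc1OCc1ccccc1 | intermediate
14 | 4-(benzyloxy)-1-ethynyl-2-methoxybenzene | COc1cc(C#C)ccc1OCc1ccccc1 | intermediate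
15 | alkyne diol | COc1cc([C@@H](C#Cc2ccc(OCc3ccccc3)c(OC)c2)[C@H](O)CO)ccc1OCc1ccccc1 | intermediate
16 | (Z)-benzylidene THF-4-ol | COc1cc([C@H]2/C(OC[C@H]2O)=C/c3ccc(OCc4ccccc4)c(OC)c3)ccc1OCc1ccccc1 | intermediate
17 | bis-O-benzyl derivative of the target | COc1cc([C@H]2[C@@H]([C@H](O)c3ccc(OCc4ccccc4)c(OC)c3)OC[C@H]2O)ccc1OCc1ccccc1 | intermediate
18 | target | COc1cc([C@H]2[C@@H]([C@H](O)c3ccc(O)c(OC)c3)OC[C@H]2O)ccc1O | target

**Totals:** 15 steps in total; the longest linear sequence is 10 steps (steps 1–6 and 12–15, or equivalently 1 and 7–11, then 12–15).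

**Three steps most likely to fail**
1. **Step 12 (benzylic epoxide opening).** The p-alkoxyaryl cation can leak SN1 character or give C2 attack, eroding stereospecificity.
   - Fallback: build the C3–C4 bond instead by Marshall–Tamaru anti-selective propargylation of TBSOCH2CHO with the enantioenriched 1,3-diarylpropargyl mesylate (Pd(0)/Et2Zn allenylzinc). This gives the same alkyne diol after desilylation.
2. **Step 13 (cycloisomerisation).** The aryl alkyne may go 6-endo, or the exocyclic enol ether may isomerise to the endocyclic tetrasubstituted isomer.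
   - Fallback: reduce the alkyne to the E-alkene (Red-Al), epoxidise it (Shi), and close the THF by base-mediated 5-exo epoxide opening. This sets C1/C2 with the correct anti relationship and replaces steps 13–14.
3. **Step 6 (Z-selective AE).** Z-allylic alcohols react slowly and may give moderate ee, and the electron-rich epoxide is acid-labile.
   - Fallback: run the AE with L-(+)-DET on the E-alkene (≥95% ee) and carry it through step 12 to the trans diol. Then invert C4 by selective primary-OH silylation, Mitsunobu with p-nitrobenzoic acid, methanolysis and desilylation.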